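The vessel was closed, stirred and isothermal, and you asked me for a quick number on it, with your forecast beside it.

| flask | G | Z | J | temperature | remark | time |
|---|---|---|---|---|---|---|
| epsilon | 0.25 M | 0.25 M | 1.2 equiv | 12 °C | run made earlier |  |
| delta | 0.25 M | 0.25 M | 1.8 equiv | 29 °C | run made earlier |  |
| alpha | 0.25 M | 0.25 M | 2.5 equiv | 12 °C | run made earlier |  |
| midnight | 0.25 M | 0.25 M | 1.50 equiv | 35 °C |  | 4.0 min |
| dusk | 0.25 M | 0.25 M | 2.20 equiv | 5 °C |  | 6.0 min |

epsilon run (percent of the G and Z together charged)

| time / min | D / % | L / % |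
|---|---|---|
| 0.250 | 0.1 | 0.6 |
| 0.417 | 0 | 0.6 |
| 0.833 | 1.9 | 0.3 |
| 1.50 | 4.6 | 0.1 |
| 3.00 | 10.9 | 0.3 |

delta run (percent of the G and Z together charged)

| time / s | D / % | L / % |
|---|---|---|
| 10.0 | 0 | 0.3 |
| 15.0 | 0.3 | 0 |
| 30.0 | 2.2 | 1.0 |
| 60.0 | 3.6 | 1.0 |

alpha run (percent of the G and Z together charged)

| time / min | D / % | L / % |
|---|---|---|
| 0.250 | 0 | 0.2 |
| 0.833 | 1.8 | 0 |
| 1.33 | 3.5 | 0 |
| 2.00 | 5.5 | 0.3 |
| 3.00 | 9.6 | 0.2 |

(standard deviation of a reading: 0.5 percentage points)

- which of the two ends with the higher excess of D over L ("neither" if they lie within 2 percentage points) (midnight / dusk / neither)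
- excess of D over L at the end, midnight
- excess of D over L at the end, dusk

- Q is single-handed; G and Z are mirror images of each other, charged as a racemate, each of them at the stated concentration
- J is a solid; its amount is given per volume of the solution
- the numbers in the tables scatter with a standard deviation of 0.5 percentage points
- at the start none of J is in solution
- an excess is the difference of the two amounts in percent of their sum
- an excess is below zero if the other one leads
- the handed part of Q does not stay in what it makes, so the products of the two hands are mirror images too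

In midnight J was the limiting reagent, at 0.375 M against 0.500 M of G and Z together. Its balance runs through Q, and I assumed that D and L each take one Q, so that [Q] divides out of the ratio of their rates. That left me one quantity to read off the last readings, with their scatter: the selectivity factor at 12 °C, s = 41.0, the D formed per L formed. The excess is then s minus one over s plus one.

| Reading | Temperature | s | Excess |
|---|---|---|---|
| epsilon and alpha, last readings | 12 °C | 41.0 | 95.2% |
| delta, last reading | 29 °C | 3.60 | 56.5% |
| delta, L one scatter lower | 29 °C | 7.20 | 75.6% |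

Delta's L stood at twice the scatter, so I held its s to be a weak reading. I committed to dusk as the higher, near 95.2%, with midnight near 75.6% from the third row.

Your forecast said dusk, with 36% for midnight and 96% for dusk, on this ground: “L changes strongly with temperature”. My midnight number stood higher than yours.

The flasks gave dusk as the higher, with midnight at 88.3% and dusk at 95.1%.

    Q + G → D (k = 0.0100 L mol⁻¹ s⁻¹, Ea = 43.0 kJ mol⁻¹)
    G ⇌ Z (k = 0.00100 s⁻¹, Ea = 77.0 kJ mol⁻¹)
    J ⇌ Q, rate k3*(cs3 - [Q]) while solid is left; crystals form when [Q] > cs3 (solubility = 0.120 M, k = 0.0200 s⁻¹)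
    Q → X (k = 1.20 × 10⁻⁵ s⁻¹, Ea = 88.0 kJ mol⁻¹)
    Q + Z → L (k = 2.20 × 10⁻⁴ L mol⁻¹ s⁻¹, Ea = 66.0 kJ mol⁻¹)
    (constants at 5 °C)

Midnight's excess means s = 16.1, above the 7.20 I had used and the forecast's 2.2 for 35 °C. Changing J alone from dusk to midnight moved the excess by 0 percentage points. I drew ln s as a straight line in temperature between 41.0 at 12 °C and 16.1 at 35 °C, and read off the neighbour, dusk repeated at 30 °C: s = 19.8, so an excess of 90.4%. That neighbour held D at 43.9% and L at 2.42%, and its excess stood at 89.6%.

All runs were computed on assumed constants.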